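**Retrosynthetic overview**

1. Late stage: O-sulfation of an axial C7 alcohol (from the C7 ketone), vinylogous Horner–Wadsworth–Emmons olefination of a C1 aldehyde, and thermodynamic equilibration of C1 at that aldehyde.
2. The C2 butenyl group and the C3=C4 alkene come together from anti-SN2' transfer of an (E)-but-2-en-2-yl copper reagent to a C4 picolinate of a C2=C3 alkene, itself made from ring-A enone 8 (CuH reduction, Rubottom oxidation, enol triflate/methyl coupling).
3. Key disconnection: ring A is closed onto ring B by a one-flask [3+3] annulation of keto ester 4 with an acetonyl unit, C1–C2 by enolate alkylation and C4–C4a by aldol condensation.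
4. Enabling feature: in ring A the methyl-bearing alkene carbon C3 is a latent ketone flanked by C2 and C4, C1 is α to the side-chain carbon (an ester at that stage), and the ring-fusion carbon C4a is a latent ketone of ring B; C1–C2 is therefore the central bond of a 1,4-dicarbonyl pair and C4–C4a an aldol bond.
5. Ring order: ring B first (asymmetric conjugate methylation/enolate alkylation of a cyclohexenone acetal sets C8 and C8a), then ring A.

Key step: step 2

Remark: locants are those of the target octahydronaphthalene (C1 dienoic acid chain, C2 butenyl, C3 methyl, C7 oxygen, C8 methyl); C1 stays epimerisable until step 9 and is written without configuration up to 17; 5 is taken as available (it is also made in one step from 2-methoxypropene and N-bromosuccinimide).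

**Route**

Step 1
Reactants: 1 1,4-dioxaspiro[4.5]dec-6-en-8-one; 2 dimethylzinc; 3 ethyl iodoacetate
Product: 4 ethyl 2-[(6R,7R)-6-methyl-8-oxo-1,4-dioxaspiro[4.5]decan-7-yl]acetate
Conditions: 2, Cu(OTf)2 (2 mol %), (S,R,R)-BINOL bis(1-phenylethyl)amine phosphoramidite (4 mol %; ligand enantiomer chosen to give 6R), toluene, −30 °C; then 3, DMPU, −30 to 0 °C
Reagents that add atoms: none
Why: Copper-catalysed asymmetric conjugate addition (Feringa type) places the methyl on the enone β-carbon under ligand control (C8), and the zinc enolate is C-alkylated by the iodoacetate anti to that methyl (C8a, trans), a conjugate addition–enolate trapping sequence.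

Step 2
Reactants: 4; 5 3-bromo-2-methoxyprop-1-ene
Product: 8 ethyl (8R,8aS)-7,7-(ethylenedioxy)-8-methyl-3-oxo-1,2,3,5,6,7,8,8a-octahydronaphthalene-1-carboxylate (C1 epimers), via alkylated enol ether 6 (not isolated), via 1,5-diketone 7 (not isolated)
Conditions: LiN(i-Pr)2 (2.2 equiv), THF/DMPU, −78 °C; 5, −78 to −40 °C; 1 M HCl, 0 °C to rt; NaHCO3; pyrrolidine/AcOH (0.2 equiv), toluene, 50 °C
Reagents that add atoms: water, O
Why: Two equivalents of amide base should give the dianion of 4 (ketone enolate towards the C5 methylene, then the ester enolate), whose ester enolate carbon displaces bromide from 5 to form C1–C2; acid then unmasks the methyl ketone, and pyrrolidinium acetate promotes enamine aldol addition of the C4 methyl carbon to the C4a ketone and dehydration, forming C4–C4a. The closest known reaction type is the enolate acetonylation/aldol condensation variant of the Robinson annulation (2-methoxyallyl bromide and Wichterle cyclohexenone annulations). Ring A closes by a 6-(enolendo)-exo-trig aldol addition, favoured by the Baldwin rules for enolates, and loss of water makes the closure irreversible. The only new stereocentre, C1, is formed without control and is left so because it stays epimerisable and is set thermodynamically in step 9; C8 and C8a of 4 are carried through, the ketone being enolised kinetically away from C8a. The step needs site selectivity (alkylation at the ester α-carbon, not at C5 or on oxygen), which rests on the higher reactivity of the last-formed, less stabilised enolate of the dianion. It also needs regioselective condensation, secured because only the fused enone can dehydrate while the bridged aldol between C5 and C3 is reversible.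

Step 3
Reactants: 8
Product: 10 ethyl (4R,4aS,8R,8aS)-7,7-(ethylenedioxy)-8-methyl-3-oxo-4-(triethylsilyloxy)decahydronaphthalene-1-carboxylate (cis-fused; C1 epimers), via silyl enol ether 9 (not isolated)
Conditions: [(Ph3P)CuH]6 (0.3 equiv), Et3SiCl, benzene/THF, rt; filtration; then mCPBA, NaHCO3, CH2Cl2, −20 °C
Reagents that add atoms: chlorotriethylsilane, CC[Si](Cl)(CC)CC; 3-chloroperbenzoic acid, O=C(OO)c1cccc(Cl)c1
Why: Stryker conjugate reduction should deliver hydride to C4a axially on the face of the C8a hydrogen, as in cuprate and copper hydride additions to octal-2-ones of this type (cis ring fusion); the copper enolate is trapped as the C3=C4 silyl enol ether, and Rubottom oxidation then attacks C4 from the convex face with silyl transfer to the new oxygen, placing the C4 oxygen cis to the C4a hydrogen.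

Step 4
Reactants: 10
Product: 11 ethyl (4R,4aS,8R,8aS)-7,7-(ethylenedioxy)-8-methyl-4-(triethylsilyloxy)-3-(trifluoromethanesulfonyloxy)-1,4,4a,5,6,7,8,8a-octahydronaphthalene-1-carboxylate (C1 epimers)
Conditions: KN(SiMe3)2, THF, −78 °C; PhNTf2, −78 to 0 °C
Reagents that add atoms: N-phenylbis(trifluoromethanesulfonimide), FC(F)(F)S(=O)(=O)N(c1ccccc1)S(=O)(=O)C(F)(F)F
Why: Kinetic deprotonation at the only unhindered α-position (the C2 methylene; C4 is tertiary and carries the silyloxy group) and O-sulfonylation give the C2=C3 enol triflate (enol triflate formation).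

Step 5
Reactants: 11; 2 dimethylzinc
Product: 12 ethyl (4R,4aS,8R,8aS)-7,7-(ethylenedioxy)-3,8-dimethyl-4-(triethylsilyloxy)-1,4,4a,5,6,7,8,8a-octahydronaphthalene-1-carboxylate (C1 epimers)
Conditions: Pd(PPh3)4 (5 mol %), THF, 0 °C to rt
Reagents that add atoms: none
Why: Negishi cross-coupling of the enol triflate installs the C3 methyl without moving the C2=C3 alkene; ester, acetal and silyl ether are tolerated.

Step 6
Reactants: 12
Product: 13 ethyl (4R,4aS,8R,8aS)-7,7-(ethylenedioxy)-4-hydroxy-3,8-dimethyl-1,4,4a,5,6,7,8,8a-octahydronaphthalene-1-carboxylate (C1 epimers)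
Conditions: HF·pyridine, pyridine, THF, 0 °C
Reagents that add atoms: none
Why: Fluoride-mediated Si–O cleavage frees the C4 allylic alcohol and leaves acetal and ester untouched.

Step 7
Reactants: 13
Product: 14 ethyl (4S,4aS,8R,8aS)-7,7-(ethylenedioxy)-3,8-dimethyl-4-(pyridine-2-carbonyloxy)-1,4,4a,5,6,7,8,8a-octahydronaphthalene-1-carboxylate (C1 epimers)
Conditions: picolinic acid, PPh3, DIAD, toluene, 0 °C to rt
Reagents that add atoms: pyridine-2-carboxylic acid, OC(=O)c1ccccn1
Why: Mitsunobu esterification displaces the oxyphosphonium group by SN2 and inverts C4, so the picolinate sits on the concave face, opposite to the face on which the butenyl group must enter.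

Step 8
Reactants: 14; 15 (E)-2-bromobut-2-ene
Product: 16 ethyl (2R,4aS,8R,8aS)-2-[(2E)-but-2-en-2-yl]-7,7-(ethylenedioxy)-3,8-dimethyl-1,2,4a,5,6,7,8,8a-octahydronaphthalene-1-carboxylate (C1 epimers)
Conditions: 15, t-BuLi (2 equiv), Et2O, −78 °C; MgBr2·OEt2; CuBr·SMe2, THF, −60 °C; then 14, −60 to −20 °C
Reagents that add atoms: none
Why: Copper-mediated allylic substitution of the picolinate (Kobayashi type, activated by magnesium chelation) should go anti-SN2', delivering the alkenyl group to C2 on the face opposite to the C4 leaving group (sets C2) while the C3=C4 alkene forms; halogen–lithium exchange and transmetalation keep the alkene geometry of 15.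

Step 9
Reactants: 16
Product: 18 (1S,2R,4aS,8R,8aR)-2-[(2E)-but-2-en-2-yl]-7,7-(ethylenedioxy)-3,8-dimethyl-1,2,4a,5,6,7,8,8a-octahydronaphthalene-1-carbaldehyde, via aldehyde epimer mixture 17 (not isolated)
Conditions: i-Bu2AlH (1.1 equiv), CH2Cl2, −78 °C; Rochelle salt; then DBU (0.2 equiv), CH2Cl2, rt
Reagents that add atoms: none
Why: Partial ester reduction stops at the aluminium hemiacetal at −78 °C, and DBU then equilibrates C1 to the epimer expected to be more stable, with the formyl group axial on ring A, cis to the C2 butenyl group and free of the peri (syn-pentane) clash with the equatorial C8 methyl that the other epimer suffers.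

Step 10
Reactants: 18; 19 triethyl 4-phosphonocrotonate
Product: 20 ethyl (2E,4E)-5-[(1S,2R,4aS,8R,8aR)-2-[(2E)-but-2-en-2-yl]-7,7-(ethylenedioxy)-3,8-dimethyl-1,2,4a,5,6,7,8,8a-octahydronaphthalen-1-yl]penta-2,4-dienoate
Conditions: LiN(SiMe3)2, THF, −78 to 0 °C
Reagents that add atoms: none
Why: Vinylogous Horner–Wadsworth–Emmons olefination with the stabilised phosphonate anion should give the (2E,4E)-dienoate; C1 is already in its stable configuration.

Step 11
Reactants: 20
Product: 21 ethyl (2E,4E)-5-[(1S,2R,4aS,8R,8aR)-2-[(2E)-but-2-en-2-yl]-3,8-dimethyl-7-oxo-1,2,4a,5,6,7,8,8a-octahydronaphthalen-1-yl]penta-2,4-dienoate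
Conditions: 1 M HCl, THF, rt
Reagents that add atoms: water, O
Why: Acid-catalysed acetal hydrolysis unveils the C7 ketone; the adjacent C8 methyl is already equatorial, and the alkenes and ester tolerate dilute acid.

Step 12
Reactants: 21
Product: 22 ethyl (2E,4E)-5-[(1S,2R,4aS,7S,8R,8aR)-2-[(2E)-but-2-en-2-yl]-7-hydroxy-3,8-dimethyl-1,2,4a,5,6,7,8,8a-octahydronaphthalen-1-yl]penta-2,4-dienoate
Conditions: LiBH(s-Bu)3 (L-Selectride), THF, −78 °C
Reagents that add atoms: none
Why: The bulky borohydride attacks the C7 ketone from the equatorial direction and gives the axial alcohol cis to the C8 methyl (as with 2-methylcyclohexanone), faster than any conjugate reduction of the dienoate at −78 °C.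

Step 13
Reactants: 22
Product: 23 ethyl (2E,4E)-5-[(1S,2R,4aS,7S,8R,8aR)-2-[(2E)-but-2-en-2-yl]-3,8-dimethyl-7-(sulfooxy)-1,2,4a,5,6,7,8,8a-octahydronaphthalen-1-yl]penta-2,4-dienoate
Conditions: SO3·pyridine, pyridine, 40 °C
Reagents that add atoms: sulfur trioxide–pyridine complex, O=S(=O)([O-])[n+]1ccccc1
Why: O-sulfonation of the secondary alcohol by the SO3 donor gives the sulfate monoester with retention at C7.

Step 14
Reactants: 23
Product: 24 (2E,4E)-5-[(1S,2R,4aS,7S,8R,8aR)-2-[(2E)-but-2-en-2-yl]-3,8-dimethyl-7-(sulfooxy)-1,2,4a,5,6,7,8,8a-octahydronaphthalen-1-yl]penta-2,4-dienoic acid (target)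
Conditions: LiOH, THF/MeOH/H2O, 0 °C to rt; then cold aq. HCl to pH 1–2, reversed-phase desalting
Reagents that add atoms: lithium hydroxide, [Li+].[OH-]
Why: Saponification cleaves the ethyl dienoate while the alkyl sulfate monoanion resists hydroxide, and cold acidification should give the free acid form.

**Compound list**

1 | 1,4-dioxaspiro[4.5]dec-6-en-8-one | O=C1C=CC2(CC1)OCCO2 | starting material
2 | dimethylzinc | C[Zn]C | starting material
3 | ethyl iodoacetate | CCOC(=O)CI | starting material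
4 | ethyl 2-[(6R,7R)-6-methyl-8-oxo-1,4-dioxaspiro[4.5]decan-7-yl]acetate (methyl and acetate arm trans) | O=C1CCC2(OCCO2)[C@H](C)[C@H]1CC(=O)OCC | intermediate
5 | 3-bromo-2-methoxyprop-1-ene | COC(=C)CBr | starting material
6 | ethyl 4-methoxy-2-[(6R,7S)-6-methyl-8-oxo-1,4-dioxaspiro[4.5]decan-7-yl]pent-4-enoate (C2 epimers) | O=C1CCC2(OCCO2)[C@H](C)[C@H]1C(CC(=C)OC)C(=O)OCC | intermediate
7 | ethyl 2-[(6R,7S)-6-methyl-8-oxo-1,4-dioxaspiro[4.5]decan-7-yl]-4-oxopentanoate (C2 epimers) | O=C1CCC2(OCCO2)[C@H](C)[C@H]1C(CC(C)=O)C(=O)OCC | intermediate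
8 | ethyl (8R,8aS)-7,7-(ethylenedioxy)-8-methyl-3-oxo-1,2,3,5,6,7,8,8a-octahydronaphthalene-1-carboxylate (C1 epimers) | CCOC(=O)C1CC(=O)C=C2CCC3(OCCO3)[C@H](C)[C@@H]12 | intermediate
9 | ethyl (4aS,8R,8aS)-7,7-(ethylenedioxy)-8-methyl-3-(triethylsilyloxy)-1,2,4a,5,6,7,8,8a-octahydronaphthalene-1-carboxylate (cis-fused; C1 epimers) | C1C(O[Si](CC)(CC)CC)=C[C@H]2CCC3(OCCO3)[C@H](C)[C@H]2C1C(=O)OCC | intermediate
10 | ethyl (4R,4aS,8R,8aS)-7,7-(ethylenedioxy)-8-methyl-3-oxo-4-(triethylsilyloxy)decahydronaphthalene-1-carboxylate (cis-fused; C1 epimers) | C1C(=O)[C@H](O[Si](CC)(CC)CC)[C@H]2CCC3(OCCO3)[C@H](C)[C@H]2C1C(=O)OCC | intermediate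
11 | ethyl (4R,4aS,8R,8aS)-7,7-(ethylenedioxy)-8-methyl-4-(triethylsilyloxy)-3-(trifluoromethanesulfonyloxy)-1,4,4a,5,6,7,8,8a-octahydronaphthalene-1-carboxylate (C1 epimers) | C1=C(OS(=O)(=O)C(F)(F)F)[C@H](O[Si](CC)(CC)CC)[C@H]2CCC3(OCCO3)[C@H](C)[C@H]2C1C(=O)OCC | intermediate
12 | ethyl (4R,4aS,8R,8aS)-7,7-(ethylenedioxy)-3,8-dimethyl-4-(triethylsilyloxy)-1,4,4a,5,6,7,8,8a-octahydronaphthalene-1-carboxylate (C1 epimers) | C1=C(C)[C@H](O[Si](CC)(CC)CC)[C@H]2CCC3(OCCO3)[C@H](C)[C@H]2C1C(=O)OCC | intermediate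
13 | ethyl (4R,4aS,8R,8aS)-7,7-(ethylenedioxy)-4-hydroxy-3,8-dimethyl-1,4,4a,5,6,7,8,8a-octahydronaphthalene-1-carboxylate (C1 epimers) | C1=C(C)[C@H](O)[C@H]2CCC3(OCCO3)[C@H](C)[C@H]2C1C(=O)OCC | intermediate
14 | ethyl (4S,4aS,8R,8aS)-7,7-(ethylenedioxy)-3,8-dimethyl-4-(pyridine-2-carbonyloxy)-1,4,4a,5,6,7,8,8a-octahydronaphthalene-1-carboxylate (C1 epimers) | C1=C(C)[C@@H](OC(=O)c3ccccn3)[C@H]2CCC4(OCCO4)[C@H](C)[C@H]2C1C(=O)OCC | intermediate
15 | (E)-2-bromobut-2-ene | C/C=C(\C)Br | starting material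
16 | ethyl (2R,4aS,8R,8aS)-2-[(2E)-but-2-en-2-yl]-7,7-(ethylenedioxy)-3,8-dimethyl-1,2,4a,5,6,7,8,8a-octahydronaphthalene-1-carboxylate (C1 epimers) | C/C=C(\C)[C@@H]1C(C)=C[C@H]2CCC3(OCCO3)[C@H](C)[C@H]2C1C(=O)OCC | intermediate
17 | (2R,4aS,8R,8aR)-2-[(2E)-but-2-en-2-yl]-7,7-(ethylenedioxy)-3,8-dimethyl-1,2,4a,5,6,7,8,8a-octahydronaphthalene-1-carbaldehyde (C1 epimers) | C/C=C(\C)[C@@H]1C(C)=C[C@H]2CCC3(OCCO3)[C@H](C)[C@H]2C1C=O | intermediate
18 | (1S,2R,4aS,8R,8aR)-2-[(2E)-but-2-en-2-yl]-7,7-(ethylenedioxy)-3,8-dimethyl-1,2,4a,5,6,7,8,8a-octahydronaphthalene-1-carbaldehyde | C/C=C(\C)[C@@H]1C(C)=C[C@H]2CCC3(OCCO3)[C@H](C)[C@H]2[C@@H]1C=O | intermediate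
19 | triethyl 4-phosphonocrotonate | CCOC(=O)/C=C/CP(=O)(OCC)OCC | starting material
20 | ethyl (2E,4E)-5-[(1S,2R,4aS,8R,8aR)-2-[(2E)-but-2-en-2-yl]-7,7-(ethylenedioxy)-3,8-dimethyl-1,2,4a,5,6,7,8,8a-octahydronaphthalen-1-yl]penta-2,4-dienoate | C/C=C(\C)[C@@H]1C(C)=C[C@H]2CCC3(OCCO3)[C@H](C)[C@H]2[C@@H]1/C=C/C=C/C(=O)OCC | intermediate
21 | ethyl (2E,4E)-5-[(1S,2R,4aS,8R,8aR)-2-[(2E)-but-2-en-2-yl]-3,8-dimethyl-7-oxo-1,2,4a,5,6,7,8,8a-octahydronaphthalen-1-yl]penta-2,4-dienoate | C/C=C(\C)[C@@H]1C(C)=C[C@H]2CCC(=O)[C@H](C)[C@H]2[C@@H]1/C=C/C=C/C(=O)OCC | intermediate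
22 | ethyl (2E,4E)-5-[(1S,2R,4aS,7S,8R,8aR)-2-[(2E)-but-2-en-2-yl]-7-hydroxy-3,8-dimethyl-1,2,4a,5,6,7,8,8a-octahydronaphthalen-1-yl]penta-2,4-dienoate | C/C=C(\C)[C@@H]1C(C)=C[C@H]2CC[C@H](O)[C@H](C)[C@H]2[C@@H]1/C=C/C=C/C(=O)OCC | intermediate
23 | ethyl (2E,4E)-5-[(1S,2R,4aS,7S,8R,8aR)-2-[(2E)-but-2-en-2-yl]-3,8-dimethyl-7-(sulfooxy)-1,2,4a,5,6,7,8,8a-octahydronaphthalen-1-yl]penta-2,4-dienoate | C/C=C(\C)[C@@H]1C(C)=C[C@H]2CC[C@H](OS(=O)(=O)O)[C@H](C)[C@H]2[C@@H]1/C=C/C=C/C(=O)OCC | intermediate
24 | (2E,4E)-5-[(1S,2R,4aS,7S,8R,8aR)-2-[(2E)-but-2-en-2-yl]-3,8-dimethyl-7-(sulfooxy)-1,2,4a,5,6,7,8,8a-octahydronaphthalen-1-yl]penta-2,4-dienoic acid | C/C=C(\C)[C@@H]1C(C)=C[C@H]2CC[C@H](OS(=O)(=O)O)[C@H](C)[C@H]2[C@@H]1/C=C/C=C/C(=O)O | target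

**Step count and risks**

Total step count: 14. Longest linear sequence: 14 steps (1 to 24).

Steps most likely to fail:

Step 2. The alkylation may take place at the ketone enolate (C5) or on oxygen instead of the ester α-carbon, the dianion may undergo Dieckmann-type self-condensation, and C8a may epimerise during the condensation. Fallback, from 1 back to 8, with the opposite polarity at C1: the zinc enolate from 1 and 2 (same copper catalyst) is intercepted with ethyl glyoxylate to give the aldol adduct ethyl 2-hydroxy-2-[(6R)-6-methyl-8-oxo-1,4-dioxaspiro[4.5]decan-7-yl]acetate F1. Mesylation and elimination (MsCl, Et3N; DBU) give the alkylidene keto ester ethyl (2E)-2-[(6R)-6-methyl-8-oxo-1,4-dioxaspiro[4.5]decan-7-ylidene]acetate F2. Robinson-type Michael addition/aldol condensation with acetone (pyrrolidine, AcOH) should then close ring A to 8, with C8a and C1 under thermodynamic control.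

Step 3. Hydride delivery to C4a may show poor facial selectivity, and silyl trapping of the copper enolate may be incomplete, which would lose the regiochemistry of the enol ether. Fallback, from 8 back to 9: heterogeneous hydrogenation (H2, Pd/C, EtOAc; no other C=C is present at this stage) should give the cis-fused ketone ethyl (4aR,8R,8aS)-7,7-(ethylenedioxy)-8-methyl-3-oxodecahydronaphthalene-1-carboxylate F3. Thermodynamic enol silylation (Et3SiOTf, Et3N), which in cis-fused 3-ketones of this type goes towards C4, then gives 9 for the same Rubottom oxidation.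

Step 7. SN2 displacement at the hindered C4 centre may give way to elimination to a diene or to ionisation with loss of configuration. Fallback, from 13 to 16, without inversion: the alcohol is converted with phenyl isocyanate into the carbamate ethyl (4R,4aS,8R,8aS)-7,7-(ethylenedioxy)-3,8-dimethyl-4-(phenylcarbamoyloxy)-1,4,4a,5,6,7,8,8a-octahydronaphthalene-1-carboxylate F4. N-Deprotonation (n-BuLi), CuI and the alkenyllithium from 15 should then transfer the butenyl group syn-SN2' (carbamate-directed cuprate substitution), which reaches the same C2 configuration and gives 16.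

Further compounds
F1 | step 2 | ethyl 2-hydroxy-2-[(6R)-6-methyl-8-oxo-1,4-dioxaspiro[4.5]decan-7-yl]acetate (diastereomer mixture) | CCOC(=O)C(O)C1[C@@H](C)C2(OCCO2)CCC1=O
F2 | step 2 | ethyl (2E)-2-[(6R)-6-methyl-8-oxo-1,4-dioxaspiro[4.5]decan-7-ylidene]acetate | CCOC(=O)/C=C1\[C@@H](C)C2(OCCO2)CCC1=O
F3 | step 3 | ethyl (4aR,8R,8aS)-7,7-(ethylenedioxy)-8-methyl-3-oxodecahydronaphthalene-1-carboxylate (cis-fused; C1 epimers) | C1C(=O)C[C@H]2CCC3(OCCO3)[C@H](C)[C@H]2C1C(=O)OCC
F4 | step 7 | ethyl (4R,4aS,8R,8aS)-7,7-(ethylenedioxy)-3,8-dimethyl-4-(phenylcarbamoyloxy)-1,4,4a,5,6,7,8,8a-octahydronaphthalene-1-carboxylate (C1 epimers) | C1=C(C)[C@H](OC(=O)Nc3ccccc3)[C@H]2CCC4(OCCO4)[C@H](C)[C@H]2C1C(=O)OCC
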